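**Retrosynthetic overview**
1. Aryl ether C–O bond: Mitsunobu coupling of umbelliferone with a (2R,3S)-epoxy alcohol, as the last step.
2. Oxirane: Sharpless asymmetric epoxidation of a (Z)-allylic alcohol, which sets both oxirane centres.
3. Lactone ring, its CH–O centre and the C(sp3)–C(sp2) bond: a new Pd-catalysed, hydroxyl-anchored alkenylative lactonisation of (S)-2-hydroxy-2-methylpent-4-enoic acid with a (Z)-alkenyl iodide.
4. Acid from (R)-lactic acid by Seebach acetal alkylation with allyl bromide (sets the tertiary carbinol); iodide from but-2-yn-1-ol by trans-hydroalumination/iodination.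
5. Ring order: lactone ring first (step 6), oxirane ring second (step 8); the coumarin bicycle is bought intact.

Assumption: the SMILES is read as the (3S,5S)-lactone (OH cis to the side chain) carrying a (2R,3S)-oxirane whose CH2OAr and CH2-lactone groups are cis (neryl-type geometry); but-2-yn-1-ol, (R)-lactic acid, allyl bromide and umbelliferone are taken as commercial.

**Route**

Step 1
Reactants: 1 but-2-yn-1-ol
Product: 3 (2Z)-3-iodobut-2-en-1-ol, via cyclic alkenylaluminate 2 (not isolated)
Conditions: NaAlH2(OCH2CH2OCH3)2 (1.5 equiv), THF, 0 °C to rt; then I2, −78 to 0 °C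
Reagents that add atoms: iodine, [I][I]
Why: hydroxyl-directed trans-hydroalumination of the propargylic alcohol puts hydride on C2 and aluminium on C3 inside a five-membered alkoxyaluminate ring, and iodinolysis of the C–Al bond with retention gives the Z iodide (I cis to CH2OH), which later places the two CH2 groups cis on the olefin.

Step 2
Reactants: 3 (2Z)-3-iodobut-2-en-1-ol
Product: 4 tert-butyl{[(2Z)-3-iodobut-2-en-1-yl]oxy}dimethylsilane
Conditions: TBSCl, imidazole, CH2Cl2, 0 °C to rt
Reagents that add atoms: tert-butyldimethylsilyl chloride (TBSCl), CC(C)(C)[Si](C)(C)Cl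
Why: imidazole-promoted silylation masks the allylic OH so that it neither binds palladium nor is oxidised in the coupling step, and the Z-alkenyl iodide is untouched.

Step 3
Reactants: 5 (R)-lactic acid
Product: 6 (2R,5R)-2-tert-butyl-5-methyl-1,3-dioxolan-4-one
Conditions: t-BuCHO, cat. TsOH·H2O, cat. H2SO4, pentane, reflux (Dean–Stark); recrystallisation from Et2O/pentane, −78 °C
Reagents that add atoms: pivalaldehyde (2,2-dimethylpropanal), CC(C)(C)C=O
Why: acid-catalysed acetalisation (first stage of Seebach self-regeneration of stereocentres) gives the dioxolanone with tert-butyl cis to methyl under thermodynamic control, so the lactate centre sets the acetal centre as 2R and crystallisation removes the minor trans isomer.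

Step 4
Reactants: 6 (2R,5R)-2-tert-butyl-5-methyl-1,3-dioxolan-4-one, 7 allyl bromide (3-bromoprop-1-ene)
Product: 9 (2R,5S)-2-tert-butyl-5-methyl-5-(prop-2-en-1-yl)-1,3-dioxolan-4-one, via lithium enolate 8 (not isolated)
Conditions: LiN(iPr)2 (commercial solution, 1.1 equiv), THF, −78 °C; then 7, −78 to −30 °C
Reagents that add atoms: none
Why: enolate alkylation (Seebach self-regeneration of stereocentres), in which the planar lithium enolate keeps the acetal centre, its tert-butyl group blocks one face and allyl bromide enters trans to it, regenerating the quaternary carbinol centre as 5S.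

Step 5
Reactants: 9 (2R,5S)-2-tert-butyl-5-methyl-5-(prop-2-en-1-yl)-1,3-dioxolan-4-one
Product: 10 (2S)-2-hydroxy-2-methylpent-4-enoic acid
Conditions: LiOH, THF/H2O, rt; then 1 M HCl to pH 2
Reagents that add atoms: lithium hydroxide, [Li+].[OH-]
Why: saponification opens the acyl acetal, the hemiacetal alkoxide sheds pivalaldehyde and the quaternary centre cannot epimerise, so acidification gives the free (S)-α-hydroxy acid.

Step 6
Reactants: 10 (2S)-2-hydroxy-2-methylpent-4-enoic acid, 4 tert-butyl{[(2Z)-3-iodobut-2-en-1-yl]oxy}dimethylsilane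
Product: 11 (3S,5R)-5-[(2Z)-4-{[tert-butyl(dimethyl)silyl]oxy}-2-methylbut-2-en-1-yl]-3-hydroxy-3-methyloxolan-2-one
Conditions: Pd2(dba)3 (2.5 mol %), P(2-furyl)3 (10 mol %), Cs2CO3 (2.2 equiv), DMF, 60 °C
Reagents that add atoms: none
Why: Proposed new method: hydroxyl-anchored alkenylative lactonisation, in which zerovalent palladium inserts into the C–I bond of 4 with retention of the Z geometry, the tertiary alkoxide of 10 replaces iodide on divalent palladium so that the homoallylic C=C is held on the metal in a five-membered chelate, the free cesium carboxylate attacks the internal alkene carbon from the face opposite the metal (5-exo anti-oxypalladation) to give a six-membered alkyl(alkenyl)palladacycle that can exist only when the carbinol oxygen and the new CH2 arm are cis on the lactone (this sets the ring CH–O centre, R in 11 and S in the target by priority change only) and in which β-hydride elimination is disfavoured, and C(sp3)–C(sp2) reductive elimination then forms the C–C bond; the closest known reaction types are the Pd-catalysed carboetherification of γ-hydroxyalkenes with alkenyl halides and the anti-oxypalladation/coupling of unsaturated carboxylic acids with organic halides.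

Step 7
Reactants: 11 (3S,5R)-5-[(2Z)-4-{[tert-butyl(dimethyl)silyl]oxy}-2-methylbut-2-en-1-yl]-3-hydroxy-3-methyloxolan-2-one
Product: 12 (3S,5R)-3-hydroxy-5-[(2Z)-4-hydroxy-2-methylbut-2-en-1-yl]-3-methyloxolan-2-one
Conditions: HF·pyridine, THF/pyridine, 0 °C to rt
Reagents that add atoms: none
Why: fluoride-mediated desilylation (Si–F bond formation) frees the primary allylic alcohol under mild conditions that leave the γ-lactone, the tertiary alcohol and the Z olefin unchanged.

Step 8
Reactants: 12 (3S,5R)-3-hydroxy-5-[(2Z)-4-hydroxy-2-methylbut-2-en-1-yl]-3-methyloxolan-2-one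
Product: 13 (3S,5S)-3-hydroxy-5-{[(2R,3S)-3-(hydroxymethyl)-2-methyloxiran-2-yl]methyl}-3-methyloxolan-2-one
Conditions: Ti(OiPr)4 (20 mol %), L-(+)-diethyl tartrate (24 mol %), t-BuOOH (decane), 4 Å molecular sieves, CH2Cl2, −20 °C
Reagents that add atoms: tert-butyl hydroperoxide, CC(C)(C)OO
Why: Katsuki–Sharpless asymmetric epoxidation, in which the titanium L-(+)-tartrate catalyst binds the allylic OH and delivers oxygen to the face that makes the CH carbon S (as nerol gives (2S,3R)-epoxynerol), and because the olefin is Z the methyl-bearing carbon becomes R, so both oxirane centres are set under catalyst control.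

Step 9
Reactants: 13 (3S,5S)-3-hydroxy-5-{[(2R,3S)-3-(hydroxymethyl)-2-methyloxiran-2-yl]methyl}-3-methyloxolan-2-one, 14 umbelliferone (7-hydroxy-2H-chromen-2-one)
Product: 15 (3S,5S)-3-hydroxy-3-methyl-5-{[(2R,3S)-2-methyl-3-{[(2-oxo-2H-chromen-7-yl)oxy]methyl}oxiran-2-yl]methyl}oxolan-2-one (CNP0246010.1)
Conditions: PPh3, DIAD, THF, 0 °C to rt
Reagents that add atoms: none
Why: Mitsunobu etherification, in which the acidic phenol (pKa about 7.8) protonates the betaine, only the primary alcohol forms the alkoxyphosphonium ion and the phenoxide displaces it by SN2 at CH2, so no stereocentre is touched and the tertiary alcohol and oxirane stay intact.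

**Compound list**
1 | but-2-yn-1-ol | CC#CCO | starting material
2 | sodium 2,2-bis(2-methoxyethoxy)-3-methyl-2,5-dihydro-1,2-oxaluminol-2-uide (cyclic alkenylaluminate) | CC1=CCO[Al-]1(OCCOC)OCCOC.[Na+] | intermediate (not isolated)
3 | (2Z)-3-iodobut-2-en-1-ol | C/C(I)=C/CO | intermediate
4 | tert-butyl{[(2Z)-3-iodobut-2-en-1-yl]oxy}dimethylsilane | C/C(I)=C/CO[Si](C)(C)C(C)(C)C | intermediate
5 | (2R)-2-hydroxypropanoic acid ((R)-lactic acid) | C[C@@H](O)C(=O)O | starting material
6 | (2R,5R)-2-tert-butyl-5-methyl-1,3-dioxolan-4-one | C[C@H]1O[C@@H](C(C)(C)C)OC1=O | intermediate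
7 | 3-bromoprop-1-ene (allyl bromide) | C=CCBr | starting material
8 | lithium (2R)-2-tert-butyl-5-methyl-2H-1,3-dioxol-4-olate (lithium enolate) | CC1=C(O[Li])O[C@H](C(C)(C)C)O1 | intermediate (not isolated)
9 | (2R,5S)-2-tert-butyl-5-methyl-5-(prop-2-en-1-yl)-1,3-dioxolan-4-one | C=CC[C@]1(C)O[C@@H](C(C)(C)C)OC1=O | intermediate
10 | (2S)-2-hydroxy-2-methylpent-4-enoic acid | C=CC[C@](C)(O)C(=O)O | intermediate
11 | (3S,5R)-5-[(2Z)-4-{[tert-butyl(dimethyl)silyl]oxy}-2-methylbut-2-en-1-yl]-3-hydroxy-3-methyloxolan-2-one | C[C@]1(O)C[C@@H](C/C(C)=C\CO[Si](C)(C)C(C)(C)C)OC1=O | intermediate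
12 | (3S,5R)-3-hydroxy-5-[(2Z)-4-hydroxy-2-methylbut-2-en-1-yl]-3-methyloxolan-2-one | C[C@]1(O)C[C@@H](C/C(C)=C\CO)OC1=O | intermediate
13 | (3S,5S)-3-hydroxy-5-{[(2R,3S)-3-(hydroxymethyl)-2-methyloxiran-2-yl]methyl}-3-methyloxolan-2-one | C[C@]1(O)C[C@@H](C[C@@]2(C)O[C@H]2CO)OC1=O | intermediate
14 | 7-hydroxy-2H-chromen-2-one (umbelliferone) | O=c1ccc2ccc(O)cc2o1 | starting material
15 | (3S,5S)-3-hydroxy-3-methyl-5-{[(2R,3S)-2-methyl-3-{[(2-oxo-2H-chromen-7-yl)oxy]methyl}oxiran-2-yl]methyl}oxolan-2-one | C[C@]1(O)C[C@@H](C[C@@]2(C)O[C@H]2COc2ccc3ccc(=O)oc3c2)OC1=O | target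

The C5 letter of the lactone changes from R (11, 12) to S (13, 15) because the side chain gains CIP priority on epoxidation, not through inversion.

**Totals**
Total step count: 9. Longest linear sequence: 7 steps (steps 3 to 9, from (R)-lactic acid); the iodide branch (steps 1 and 2) joins at step 6.

**Steps most likely to fail, with fallbacks**

Step 6 (the proposed new step). Risks are Heck-type insertion of the alkenylpalladium into the terminal olefin, β-hydride elimination to an enol lactone, and a poor cis/trans ratio if the un-anchored pathway competes. The fallback uses known chemistry, sets out from 9 and 4, and comes back at 11. Enantioselective Pt-catalysed diboration of the terminal olefin of 9 (Pt(dba)3, TADDOL-derived phosphonite ligand, B2(pin)2, THF, 60 °C) gives (2R,5S)-5-[(2R)-2,3-bis(4,4,5,5-tetramethyl-1,3,2-dioxaborolan-2-yl)propyl]-2-tert-butyl-5-methyl-1,3-dioxolan-4-one F1. The ligand enantiomer is the one that gives the R-configured secondary C–B centre; I have not fixed which enantiomer that is, so it is chosen by a small-scale test against its antipode. Suzuki–Miyaura coupling of the primary C–B bond with 4 (Pd(OAc)2, RuPhos, KOH, THF/H2O, 70 °C) keeps the Z geometry. The aqueous KOH also opens the dioxolanone with loss of pivalaldehyde, giving potassium (2S,4R,6Z)-8-{[tert-butyl(dimethyl)silyl]oxy}-2-hydroxy-2,6-dimethyl-4-(4,4,5,5-tetramethyl-1,3,2-dioxaborolan-2-yl)oct-6-enoate F2. Oxidation of the C–B bond with retention (NaOH, H2O2, 0 °C) gives potassium (2S,4R,6Z)-8-{[tert-butyl(dimethyl)silyl]oxy}-2,4-dihydroxy-2,6-dimethyloct-6-enoate F3. Acidification to pH 3 with HCl closes F3 to lactone 11.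

Step 8. Z-trisubstituted allylic alcohols react more slowly and less selectively, the α-hydroxy lactone may tie up titanium, and the tertiary OH could open the activated oxirane. The fallback sets out from 11 and comes back at 13, with no directing hydroxyl and no titanium. Shi epoxidation of the silyl ether 11 uses the L-fructose-derived ketone (the antipode of the usual D-fructose-derived catalyst, chosen by the spiro transition-state model to make the CH carbon S), KHSO5 (as 2KHSO5·KHSO4·K2SO4), K2CO3 buffer, Bu4NHSO4, MeCN/dimethoxymethane/H2O, 0 °C. This gives (3S,5S)-5-{[(2R,3S)-3-({[tert-butyl(dimethyl)silyl]oxy}methyl)-2-methyloxiran-2-yl]methyl}-3-hydroxy-3-methyloxolan-2-one F4. Desilylation with HF·pyridine then gives 13.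

Step 9. The Mitsunobu reaction on a hindered epoxy alcohol can stall or give elimination, and the product must be separated from Ph3PO. The fallback sets out from 13 and comes back at 15 by Williamson alkylation instead of redox condensation. Selective sulfonylation of the primary alcohol (TsCl, Et3N, cat. DMAP, CH2Cl2, 0 °C) gives (3S,5S)-3-hydroxy-3-methyl-5-{[(2R,3S)-2-methyl-3-{[(4-methylbenzenesulfonyl)oxy]methyl}oxiran-2-yl]methyl}oxolan-2-one F5. Phenoxide displacement at the primary carbon with umbelliferone 14 (K2CO3, DMF, 50 °C) gives 15; the fully substituted oxirane carbon is shielded from attack.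

**Further compounds**
F1 | step 6 | (2R,5S)-5-[(2R)-2,3-bis(4,4,5,5-tetramethyl-1,3,2-dioxaborolan-2-yl)propyl]-2-tert-butyl-5-methyl-1,3-dioxolan-4-one | CC1(C)OB(OC1(C)C)C[C@@H](B1OC(C)(C)C(C)(C)O1)C[C@]1(C)O[C@@H](C(C)(C)C)OC1=O
F2 | step 6 | potassium (2S,4R,6Z)-8-{[tert-butyl(dimethyl)silyl]oxy}-2-hydroxy-2,6-dimethyl-4-(4,4,5,5-tetramethyl-1,3,2-dioxaborolan-2-yl)oct-6-enoate | C[C@](O)(C[C@@H](C/C(C)=C\CO[Si](C)(C)C(C)(C)C)B1OC(C)(C)C(C)(C)O1)C(=O)[O-].[K+]
F3 | step 6 | potassium (2S,4R,6Z)-8-{[tert-butyl(dimethyl)silyl]oxy}-2,4-dihydroxy-2,6-dimethyloct-6-enoate | C[C@](O)(C[C@H](O)C/C(C)=C\CO[Si](C)(C)C(C)(C)C)C(=O)[O-].[K+]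
F4 | step 8 | (3S,5S)-5-{[(2R,3S)-3-({[tert-butyl(dimethyl)silyl]oxy}methyl)-2-methyloxiran-2-yl]methyl}-3-hydroxy-3-methyloxolan-2-one | C[C@]1(O)C[C@@H](C[C@@]2(C)O[C@H]2CO[Si](C)(C)C(C)(C)C)OC1=O
F5 | step 9 | (3S,5S)-3-hydroxy-3-methyl-5-{[(2R,3S)-2-methyl-3-{[(4-methylbenzenesulfonyl)oxy]methyl}oxiran-2-yl]methyl}oxolan-2-one | C[C@]1(O)C[C@@H](C[C@@]2(C)O[C@H]2COS(=O)(=O)c2ccc(C)cc2)OC1=O
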